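**Plan**
- Retrosynthesis cuts, in this order: the O–CH2Ph bond of a benzyl ether on the phenol; the CH2–CH2 bond between C8 and C9 of the hexacosyl chain (counted from the ester oxygen; C19/C18 from the methyl end); the ester C(=O)–O bond.
- Forward: acid 1 and alkenol 2 give the C8 ester 3; the chain is completed as C8 + C18 by Ni–H reductive hydroalkylation of the terminal alkene of 3 with iodide 4 to give 5; hydrogenolysis then frees the phenol of 6.
- Enabling feature: the bond lies in an unbranched polymethylene chain. Both of its carbons are CH2 groups with only CH2 neighbours, far from the ester oxygen and the benzene ring, so one can be the terminal carbon of a monosubstituted alkene and the other a primary iodide carbon.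
- Helper: a benzyl ether on the para-oxygen of the benzene ring, because a free ArO–H would donate H to Ni–H and to alkyl radicals; it is removed in the last step.
- Stereochemistry: the target has no stereocentre and no C=C bond, so none has to be set.

Key step: step 2

**Step 1**
Reactants: 1 3-[4-(benzyloxy)phenyl]propanoic acid; 2 oct-7-en-1-ol
Product: 3 oct-7-en-1-yl 3-[4-(benzyloxy)phenyl]propanoate
Conditions: DCC (1.1 equiv), DMAP (0.1 equiv), CH2Cl2, 0 °C → rt
Reagents that add atoms: none
Why: Steglich esterification, in which DMAP-catalysed acyl transfer from the carbodiimide-activated acid to the primary alcohol should proceed at room temperature without touching the terminal alkene or the aryl benzyl ether; no stereocentre is formed.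

**Step 2**
Reactants: 3 oct-7-en-1-yl 3-[4-(benzyloxy)phenyl]propanoate; 4 1-iodooctadecane (1.5 equiv)
Product: 5 hexacosyl 3-[4-(benzyloxy)phenyl]propanoate
Conditions: NiBr2·diglyme (10 mol %), 4,4'-di-tert-butyl-2,2'-bipyridine (12 mol %), (EtO)2MeSiH (2.5 equiv), Na2CO3 (3 equiv), DMA/THF, 30 °C
Reagents that add atoms: none
Why: A bipyridine-ligated nickel hydride, generated from the silane and carbonate, should add across the C7=C8 bond of 3 with nickel on the terminal C8; the octadecyl radical formed from 4 by halogen abstraction is captured at nickel, and C(sp3)–C(sp3) reductive elimination forms the C8–C1' bond. The closest known reaction type is the Ni–H-catalysed anti-Markovnikov reductive hydroalkylation of unactivated terminal olefins with primary alkyl iodides, with a hydrosilane as hydride source. No ring is closed and no stereocentre is created, since both carbons of the new bond become CH2 groups. The step needs linear regioselectivity, cross- over homo-coupling, and inertness of the ester and benzyl ether. Regioselectivity should be secured by the monosubstituted alkene, which gives the least hindered primary alkylnickel, and by the six CH2 groups that separate it from the ester oxygen, so no heteroatom draws the metal along the chain. Cross-selectivity is built in because only the alkene can accept the hydride and only the iodide can supply the radical, and the benzyl cap removes the O–H that would quench Ni–H and alkyl radicals.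

**Step 3**
Reactants: 5 hexacosyl 3-[4-(benzyloxy)phenyl]propanoate
Product: 6 hexacosyl 3-(4-hydroxyphenyl)propanoate
Conditions: H2 (1 atm), 10 % Pd/C, THF/EtOAc, 40 °C
Reagents that add atoms: none
Why: Heterogeneous catalytic hydrogenolysis of the benzylic C–O bond of the aryl benzyl ether should release the phenol and toluene under neutral conditions that leave the saturated ester and alkyl chain untouched; no stereocentre is involved.

**Compound list**
1 | 3-[4-(benzyloxy)phenyl]propanoic acid | O=C(O)CCc1ccc(OCc2ccccc2)cc1 | starting material
2 | oct-7-en-1-ol | C=CCCCCCCO | starting material
3 | oct-7-en-1-yl 3-[4-(benzyloxy)phenyl]propanoate | C=CCCCCCCOC(=O)CCc1ccc(OCc2ccccc2)cc1 | intermediate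
4 | 1-iodooctadecane | CCCCCCCCCCCCCCCCCCI | starting material
5 | hexacosyl 3-[4-(benzyloxy)phenyl]propanoate | CCCCCCCCCCCCCCCCCCCCCCCCCCOC(=O)CCc1ccc(OCc2ccccc2)cc1 | intermediate
6 | hexacosyl 3-(4-hydroxyphenyl)propanoate | CCCCCCCCCCCCCCCCCCCCCCCCCCOC(=O)CCc1ccc(O)cc1 | target

Total step count: 3
Longest linear sequence: 3 steps (1 → 3 → 5 → 6)

**Steps most likely to fail**

Step 2. The alkylnickel formed from the alkene may migrate along the chain before it is captured, which would give branched C–C bonds. Nickel hydride may also reduce the iodide or saturate and isomerise the alkene faster than the cross-coupling. The fallback fixes the regiochemistry stoichiometrically and replaces the reductive radical coupling with a two-electron cross-coupling. It sets out from 3, which is hydroborated with 9-BBN (THF, 0 °C → rt) to give 8-(9-borabicyclo[3.3.1]nonan-9-yl)octyl 3-[4-(benzyloxy)phenyl]propanoate F1. Without isolation, F1 is submitted to an alkyl–alkyl Suzuki–Miyaura coupling with commercial 1-bromooctadecane [Pd(OAc)2, PCy3, K3PO4·H2O, THF, rt]. This forms the same CH2–CH2 bond and comes back to the route at 5.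

Step 3. Hydrogenolysis may stall through poisoning of the palladium surface by traces of iodide or nickel carried over from step 2, or through poor solubility of the waxy substrate. The fallback dispenses with the deprotection. It sets out from 5, which is saponified (LiOH, THF/MeOH/H2O, 50 °C) to hexacosan-1-ol F2. F2 is then esterified with commercial, unprotected 3-(4-hydroxyphenyl)propanoic acid under Fischer conditions (cat. TsOH, toluene, reflux, Dean–Stark). Only the aliphatic alcohol should be acylated, since the phenol is too poor a nucleophile under acid catalysis, and the sequence comes back to the route at 6.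

Step 1. The carbodiimide-activated acid may rearrange by O→N acyl migration to an unreactive N-acylurea, and the urea by-product may be carried into the nickel step. The fallback forms the ester by alkylation of the carboxylate instead of acylation of the alcohol. It sets out from 2, which is converted (MsCl, Et3N, CH2Cl2, 0 °C) into oct-7-en-1-yl methanesulfonate F3. Acid 1 is then O-alkylated with F3 (Cs2CO3, DMF, 50 °C) in an SN2 esterification, which comes back to the route at 3.

**Further compounds**
F1 | step 2 | 8-(9-borabicyclo[3.3.1]nonan-9-yl)octyl 3-[4-(benzyloxy)phenyl]propanoate | O=C(CCc1ccc(OCc2ccccc2)cc1)OCCCCCCCCB1C2CCCC1CCC2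
F2 | step 3 | hexacosan-1-ol | CCCCCCCCCCCCCCCCCCCCCCCCCCO
F3 | step 1 | oct-7-en-1-yl methanesulfonate | C=CCCCCCCOS(C)(=O)=O
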